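**Retrosynthetic overview**

- The target is (3R,3aR,6S,6aS)-3,6-bis(3,4-dimethoxyphenyl)tetrahydro-1H,3H-furo[3,4-c]furan-3a-ol, with both aryl groups on the concave face. The last ring carbon (C3) is held as a lactone carbonyl until the end: aryllithium addition, convex-face Et3SiH reduction of the lactol, then O-debenzylation.
- The bicyclic α-benzyloxy lactone comes from a monocyclic α-diazo-γ-butyrolactone whose side-chain carbinol carries a benzyloxymethyl acetal. A rhodium carbenoid is trapped as an oxonium ylide, and a [1,2]-shift forms the C4H2–C3a bond, the tetrahydrofuran ring, the quaternary stereocentre and its oxygen in one operation.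
- The diazo lactone comes from a γ-lactone built by an MgCl2-catalysed anti-aldol of a succinate N-acyloxazolidinone with veratraldehyde, which sets C6 and C6a. Ring order: butyrolactone (step 5), then tetrahydrofuran (step 7, through a transient six-membered ylide ring); the lactone becomes the second aryl-tetrahydrofuran in steps 8–9.
- Enabling feature: in the ring O5–C4H2–C3a(OH)–C6a–C6, the ring oxygen O5, the methylene C4 and the hydroxyl oxygen on C3a form an O–CH2–C–O array. This is a formaldehyde acetal (O–CH2–O) of the C6 carbinol with C3a inserted into one C–O bond. C3a is also α to C3, so with C3 as a lactone carbonyl (ring C3a–C3–O2–C1–C6a) C3a can be the carbenoid carbon.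

Key step: step 7

Assumption: the MgCl2-catalysed anti-aldol is taken to react through the chelated Z-enolate on the face opposite the benzyl group of the (S)-auxiliary; if the opposite sense were found, the (R)-auxiliary would be used and nothing else changes.

**Step 1**
Reactants: 1 (S)-4-benzyl-1,3-oxazolidin-2-one; 2 4-tert-butoxy-4-oxobutanoic acid (mono-tert-butyl succinate)
Product: 4 tert-butyl 4-[(4S)-4-benzyl-2-oxo-1,3-oxazolidin-3-yl]-4-oxobutanoate, via mixed pivalic anhydride 3 (not isolated)
Conditions: 2, PivCl, Et3N, THF, −20 °C; then 1, LiCl, −20 °C → rt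
Reagents that add atoms: none
Why: Mixed-anhydride N-acylation of the oxazolidinone, which attacks the less hindered succinyl carbonyl; no stereocentre is formed.

**Step 2**
Reactants: 4; 5 3,4-dimethoxybenzaldehyde
Product: 7 tert-butyl (3R,4S)-3-{[(4S)-4-benzyl-2-oxo-1,3-oxazolidin-3-yl]carbonyl}-4-(3,4-dimethoxyphenyl)-4-hydroxybutanoate, via aldol trimethylsilyl ether 6 (not isolated)
Conditions: MgCl2 (10 mol %), Et3N, Me3SiCl, EtOAc, rt; then 1 M HCl, THF, 0 °C
Reagents that add atoms: none
Why: Magnesium-catalysed soft-enolisation anti-aldol of an N-acyloxazolidinone with a non-enolisable aryl aldehyde; the chelated Z-enolate reacts on the face away from the benzyl group to set both stereocentres (3R,4S, anti), and silylation of the aldolate gives turnover.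

**Step 3**
Reactants: 7
Product: 8 tert-butyl (3R,4S)-3-{[(4S)-4-benzyl-2-oxo-1,3-oxazolidin-3-yl]carbonyl}-4-[(benzyloxy)methoxy]-4-(3,4-dimethoxyphenyl)butanoate
Conditions: BnOCH2Cl, iPr2NEt, CH2Cl2, 0 °C → rt
Reagents that add atoms: benzyl chloromethyl ether, ClCOCc1ccccc1
Why: O-alkylation of the secondary alcohol with an α-chloro ether under amine base (benzyloxymethyl ether formation), which leaves both stereocentres untouched and installs the O–CH2–O unit used in step 7.

**Step 4**
Reactants: 8
Product: 9 tert-butyl (3S,4S)-4-[(benzyloxy)methoxy]-4-(3,4-dimethoxyphenyl)-3-(hydroxymethyl)butanoate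
Conditions: LiBH4, H2O (1 equiv), Et2O, 0 °C
Reagents that add atoms: none
Why: Reductive cleavage of the N-acyloxazolidinone to the primary alcohol; the tert-butyl ester is not reduced at 0 °C and the auxiliary is recovered.

**Step 5**
Reactants: 9
Product: 10 (4S)-4-{(S)-[(benzyloxy)methoxy](3,4-dimethoxyphenyl)methyl}oxolan-2-one
Conditions: KOtBu (10 mol %), THF, 0 °C
Reagents that add atoms: none
Why: Alkoxide-catalysed lactonisation (5-exo-trig transesterification) of the γ-hydroxy ester; the stereocentre is β to the carbonyl and cannot epimerise.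

**Step 6**
Reactants: 10
Product: 12 (4S)-4-{(S)-[(benzyloxy)methoxy](3,4-dimethoxyphenyl)methyl}-3-diazooxolan-2-one, via α-trifluoroacetyl lactone 11 (not isolated)
Conditions: LiN(SiMe3)2, THF, −78 °C; CF3CO2CH2CF3; then 4-acetamidobenzenesulfonyl azide, Et3N, H2O, MeCN, rt
Reagents that add atoms: 4-acetamidobenzenesulfonyl azide, CC(=O)Nc1ccc(cc1)S(=O)(=O)N=[N+]=[N-]
Why: Regitz diazo transfer in its detrifluoroacetylative form: Claisen trifluoroacetylation activates the only enolisable CH2, and the sulfonyl azide then delivers N2 with loss of the trifluoroacetyl group.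

**Step 7**
Reactants: 12
Product: 13 (3aS,4S,6aR)-6a-(benzyloxy)-4-(3,4-dimethoxyphenyl)tetrahydro-1H,3H-furo[3,4-c]furan-1-one
Conditions: Rh2(OPiv)4 (2 mol %), CH2Cl2, −40 °C → rt, slow addition of 12
Reagents that add atoms: none
Why: Rh2(OPiv)4 turns the diazo group into an electrophilic rhodium carbenoid at the lactone α-carbon, which is captured by the outer (benzyl-bearing) oxygen of the benzyloxymethyl acetal to give a six-membered cyclic oxonium ylide. The oxonium-activated O–CH2 bond then ionises with help from the lone pair of the benzylic ether oxygen, and the oxocarbenium/lactone-enolate pair recombines at the enolate carbon (a Stevens-type [1,2]-shift), forming the CH2–C bond, leaving the benzyloxy oxygen on the new quaternary carbon and giving N2 as the only by-product. The closest known reaction type is the rhodium-catalysed oxonium ylide formation/[1,2]-shift of diazocarbonyl compounds tethered to acetals, in which the acetal carbon migrates to the carbenoid carbon. The tetrahydrofuran ring closes by contraction of the six-membered ylide, a five-membered C–C recombination of the enolate carbon with the oxocarbenium carbon (formally 5-(enolexo)-endo-trig), while the lactone ring is untouched. The one new stereocentre, the quaternary O-bearing carbon, is fixed by the adjacent ring CH stereocentre through the three-atom tether, because only the cis-fused bicyclo[3.3.0] lactone can form. Ylide capture must outrun 1,2-hydride migration, C–H insertion into the acetal CH2 or the veratryl ring, and benzyl migration; this rests on the Lewis-basic acetal oxygen held six atoms from the carbenoid carbon, the bulky carboxylate ligands at low temperature, and the far easier heterolysis of an acetal C–O bond than of a benzyl C–O bond.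

**Step 8**
Reactants: 13; 14 4-bromo-1,2-dimethoxybenzene
Product: 16 (3aS,4S,6aR)-6a-(benzyloxy)-1,4-bis(3,4-dimethoxyphenyl)tetrahydro-1H,3H-furo[3,4-c]furan-1-ol (hemiketal mixture at C1), via 3,4-dimethoxyphenyllithium 15 (not isolated)
Conditions: 14, n-BuLi, THF, −78 °C; then 13, −78 °C; NH4Cl
Reagents that add atoms: none
Why: Bromine–lithium exchange followed by single addition of the aryllithium to the γ-lactone, which stops at the lithium hemiketalate at −78 °C; the hemiketal centre is uncontrolled and is erased in step 9.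

**Step 9**
Reactants: 16
Product: 17 (3R,3aR,6S,6aS)-3a-(benzyloxy)-3,6-bis(3,4-dimethoxyphenyl)tetrahydro-1H,3H-furo[3,4-c]furan
Conditions: Et3SiH, BF3·OEt2, CH2Cl2, −78 → −40 °C
Reagents that add atoms: none
Why: Lewis acid-promoted ionic hydrogenation of the aryl hemiketal (the C-aryl glycoside type of lactol reduction); the aryl-stabilised cyclic oxocarbenium ion should take hydride on the convex face of the cis-bicyclo[3.3.0] core, cis to the adjacent benzyloxy group, placing the new aryl group on the concave face (3R).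

**Step 10**
Reactants: 17
Product: 18 (3R,3aR,6S,6aS)-3,6-bis(3,4-dimethoxyphenyl)tetrahydro-1H,3H-furo[3,4-c]furan-3a-ol (target)
Conditions: H2 (1 atm), Pd(OH)2/C, EtOAc, rt
Reagents that add atoms: none
Why: Hydrogenolysis of the tertiary alkyl benzyl ether under neutral conditions; the ring benzylic C–O bonds of the non-phenolic dimethoxyphenyl groups are expected to react much more slowly without acid.

**Compound list**

1 | (S)-4-benzyl-1,3-oxazolidin-2-one | O=C1N[C@@H](Cc2ccccc2)CO1 | starting material
2 | 4-tert-butoxy-4-oxobutanoic acid | OC(=O)CCC(=O)OC(C)(C)C | starting material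
3 | 4-tert-butoxy-4-oxobutanoic pivalic anhydride | CC(C)(C)C(=O)OC(=O)CCC(=O)OC(C)(C)C | intermediate (not isolated)
4 | tert-butyl 4-[(4S)-4-benzyl-2-oxo-1,3-oxazolidin-3-yl]-4-oxobutanoate | CC(C)(C)OC(=O)CCC(=O)N1C(=O)OC[C@@H]1Cc1ccccc1 | intermediate
5 | 3,4-dimethoxybenzaldehyde | COc1ccc(C=O)cc1OC | starting material
6 | trimethylsilyl ether of 7 | COc1ccc([C@@H](O[Si](C)(C)C)[C@H](C(=O)N2C(=O)OC[C@@H]2Cc2ccccc2)CC(=O)OC(C)(C)C)cc1OC | intermediate (not isolated)
7 | tert-butyl (3R,4S)-3-{[(4S)-4-benzyl-2-oxo-1,3-oxazolidin-3-yl]carbonyl}-4-(3,4-dimethoxyphenyl)-4-hydroxybutanoate | COc1ccc([C@@H](O)[C@H](C(=O)N2C(=O)OC[C@@H]2Cc2ccccc2)CC(=O)OC(C)(C)C)cc1OC | intermediate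
8 | tert-butyl (3R,4S)-3-{[(4S)-4-benzyl-2-oxo-1,3-oxazolidin-3-yl]carbonyl}-4-[(benzyloxy)methoxy]-4-(3,4-dimethoxyphenyl)butanoate | COc1ccc([C@@H](OCOCc2ccccc2)[C@H](C(=O)N3C(=O)OC[C@@H]3Cc3ccccc3)CC(=O)OC(C)(C)C)cc1OC | intermediate
9 | tert-butyl (3S,4S)-4-[(benzyloxy)methoxy]-4-(3,4-dimethoxyphenyl)-3-(hydroxymethyl)butanoate | COc1ccc([C@@H](OCOCc2ccccc2)[C@H](CO)CC(=O)OC(C)(C)C)cc1OC | intermediate
10 | (4S)-4-{(S)-[(benzyloxy)methoxy](3,4-dimethoxyphenyl)methyl}oxolan-2-one | COc1ccc([C@@H](OCOCc2ccccc2)[C@@H]2COC(=O)C2)cc1OC | intermediate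
11 | 3-trifluoroacetyl derivative of 10 (epimers/enol at C3) | COc1ccc([C@@H](OCOCc2ccccc2)[C@@H]2COC(=O)C2C(=O)C(F)(F)F)cc1OC | intermediate (not isolated)
12 | (4S)-4-{(S)-[(benzyloxy)methoxy](3,4-dimethoxyphenyl)methyl}-3-diazooxolan-2-one | COc1ccc([C@@H](OCOCc2ccccc2)[C@@H]2COC(=O)C2=[N+]=[N-])cc1OC | intermediate
13 | (3aS,4S,6aR)-6a-(benzyloxy)-4-(3,4-dimethoxyphenyl)tetrahydro-1H,3H-furo[3,4-c]furan-1-one | COc1ccc([C@H]2OC[C@@]3(OCc4ccccc4)C(=O)OC[C@@H]23)cc1OC | intermediate
14 | 4-bromo-1,2-dimethoxybenzene | COc1ccc(Br)cc1OC | starting material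
15 | 3,4-dimethoxyphenyllithium | [Li]c1ccc(OC)c(OC)c1 | intermediate (not isolated)
16 | (3aS,4S,6aR)-6a-(benzyloxy)-1,4-bis(3,4-dimethoxyphenyl)tetrahydro-1H,3H-furo[3,4-c]furan-1-ol (hemiketal mixture) | COc1ccc([C@H]2OC[C@@]3(OCc4ccccc4)C(O)(c4ccc(OC)c(OC)c4)OC[C@@H]23)cc1OC | intermediate
17 | (3R,3aR,6S,6aS)-3a-(benzyloxy)-3,6-bis(3,4-dimethoxyphenyl)tetrahydro-1H,3H-furo[3,4-c]furan | COc1ccc([C@H]2OC[C@@]3(OCc4ccccc4)[C@@H](c4ccc(OC)c(OC)c4)OC[C@@H]23)cc1OC | intermediate
18 | (3R,3aR,6S,6aS)-3,6-bis(3,4-dimethoxyphenyl)tetrahydro-1H,3H-furo[3,4-c]furan-3a-ol | COc1ccc([C@H]2OC[C@@]3(O)[C@@H](c4ccc(OC)c(OC)c4)OC[C@@H]23)cc1OC | target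

**Step count and risks**

Total steps: 10. Longest linear sequence: 10 steps (from 1 and 2 to 18).

Steps most likely to fail:

1. Step 7. The carbenoid may be consumed before the acetal oxygen captures it: by 1,2-hydride migration from the ring CH (butenolide), by C–H insertion into the acetal CH2 or the electron-rich aryl ring, or, inside the ylide, by benzyl migration instead of acetal-carbon migration. Fallback: the same CH2–C bond is closed by polar chemistry from lactone 10. Enolate hydroxylation (LiN(SiMe3)2, then 2-(phenylsulfonyl)-3-phenyloxaziridine, THF, −78 °C) should give the 3,4-trans α-hydroxy lactone F1. Benzylation (BnBr, Ag2O, CH2Cl2) gives the α-benzyloxy lactone F2. O-silylation (LiN(SiMe3)2, Me3SiCl, THF, −78 °C) gives the silyl ketene acetal F3, which is treated without isolation with Me3SiOTf (CH2Cl2, −78 °C). The benzyloxymethyl acetal ionises to the oxocarbenium ion on the side-chain oxygen, and the ketene acetal carbon traps it in an intramolecular Mukaiyama-type alkylation. This rejoins the route at 13.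

2. Step 9. BF3 may ionise the benzylic ether already present (epimerisation of the concave aryl group or reductive ring opening), or hydride may be delivered from the concave face. Fallback: from hemiketal 16, Zn(BH4)2 (Et2O, −20 °C) reduces the ring-opened hydroxy ketone tautomer under chelation control by the benzyloxy group. Hydride enters from the side of the ring CH2 and should give the diol F4 with the (R)-carbinol. Selective sulfonylation of the primary alcohol (MsCl, 2,4,6-collidine, CH2Cl2, −20 °C) gives the mesylate F5. NaH (THF, 0 °C) then closes the ring by Williamson displacement with retention at the benzylic carbon, rejoining at 17.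

3. Step 10. The two ring benzylic C–O bonds may be hydrogenolysed in competition with the hindered tertiary benzyl ether. Fallback: the benzyl group is removed before the second aryl ring is present. From 13, hydrogenolysis (H2, Pd(OH)2/C, EtOAc) gives the hydroxy lactone F6, in which only one ring benzylic ether is exposed. Excess 15 (from 14 and n-BuLi, THF, −78 °C) gives the dihydroxy hemiketal F7, and Et3SiH/BF3·OEt2 (CH2Cl2, −78 → −40 °C) reduces it directly to 18.

**Further compounds**

F1 | step 7 | (3S,4R)-4-{(S)-[(benzyloxy)methoxy](3,4-dimethoxyphenyl)methyl}-3-hydroxyoxolan-2-one (3,4-trans) | COc1ccc([C@@H](OCOCc2ccccc2)[C@@H]3COC(=O)[C@H]3O)cc1OC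
F2 | step 7 | (3S,4S)-3-(benzyloxy)-4-{(S)-[(benzyloxy)methoxy](3,4-dimethoxyphenyl)methyl}oxolan-2-one (3,4-trans) | COc1ccc([C@@H](OCOCc2ccccc2)[C@@H]3COC(=O)[C@H]3OCc4ccccc4)cc1OC
F3 | step 7 | trimethylsilyl ketene acetal of F2 (3-benzyloxy-2-trimethylsilyloxy-4,5-dihydrofuran) | COc1ccc([C@@H](OCOCc2ccccc2)[C@@H]3COC(O[Si](C)(C)C)=C3OCc4ccccc4)cc1OC
F4 | step 9 | [(2S,3S,4R)-4-(benzyloxy)-2-(3,4-dimethoxyphenyl)-4-[(R)-(3,4-dimethoxyphenyl)(hydroxy)methyl]oxolan-3-yl]methanol | COc1ccc([C@H]2OC[C@@](OCc3ccccc3)([C@H](O)c3ccc(OC)c(OC)c3)[C@H]2CO)cc1OC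
F5 | step 9 | primary methanesulfonate of F4 | COc1ccc([C@H]2OC[C@@](OCc3ccccc3)([C@H](O)c3ccc(OC)c(OC)c3)[C@H]2COS(C)(=O)=O)cc1OC
F6 | step 10 | (3aS,4S,6aR)-4-(3,4-dimethoxyphenyl)-6a-hydroxytetrahydro-1H,3H-furo[3,4-c]furan-1-one | COc1ccc([C@H]2OC[C@@]3(O)C(=O)OC[C@@H]23)cc1OC
F7 | step 10 | (3aS,4S,6aR)-1,4-bis(3,4-dimethoxyphenyl)tetrahydro-1H,3H-furo[3,4-c]furan-1,6a-diol (hemiketal mixture) | COc1ccc([C@H]2OC[C@@]3(O)C(O)(c4ccc(OC)c(OC)c4)OC[C@@H]23)cc1OC
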